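## Retrosynthetic overview
- The target's 7-carbinol disconnects to the 7-aryl ketone, which is reduced with delivery of hydride from the cis-hydroxymethyl group.
- The ketone-bearing 2-aryl-tetrahydrofuran disconnects at the C7'–O bond, formed by anodic benzylic (p-quinone methide) oxa-cyclisation of a 7-oxo seco-diol. This is the only ring formed.
- The 7-oxo seco-diol comes from the 7-hydroxy-secolignan by benzylic-alcohol oxidation.
- That secolignan comes from lactone reduction of the knotwood lignan 7-hydroxymatairesinol, which supplies both ring-carbon stereocentres (C8, C8').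

Assumption: commercial 7-hydroxymatairesinol is the (8R,8'R) lignan with C7 as an epimeric mixture (7S major). C7 is oxidised away in step 2, so its configuration is irrelevant.

## Route

**Step 1**
Reactants: 1, (3R,4R)-7-hydroxymatairesinol, the knotwood lignan
Product: 2, (2R,3R)-1,4-bis(4-hydroxy-3-methoxyphenyl)-2,3-bis(hydroxymethyl)butan-1-ol (7-hydroxysecoisolariciresinol, C1 epimeric)
Conditions: LiAlH4 (5 equiv), THF, 0 °C → rt, 3 h; Rochelle-salt work-up
Reagents that add atoms: none
Why: Hydride reduction of the lactone to the diol (as for matairesinol → secoisolariciresinol) leaves the aryl ether, phenol (as phenolate) and benzylic-alcohol groups untouched. The C8/C8' centres are not epimerisable and are carried through unchanged.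

**Step 2**
Reactants: 2
Product: 3, (2R,3R)-2,3-bis(hydroxymethyl)-1,4-bis(4-hydroxy-3-methoxyphenyl)butan-1-one (7-oxo-secoisolariciresinol)
Conditions: activated MnO2 (15 equiv), acetone, rt, 6 h
Reagents that add atoms: none
Why: MnO2 oxidises only the benzylic secondary alcohol, not the non-activated primary alcohols, and this destroys the C7 epimer issue. The aryl ketone does two jobs: it removes the C7 benzylic C–H, and it makes that ring a p-hydroxyphenyl ketone that is hard to oxidise in step 3.

**Step 3**
Reactants: 3
Product: 4, (4-hydroxy-3-methoxyphenyl)[(3R,4R,5S)-4-(hydroxymethyl)-5-(4-hydroxy-3-methoxyphenyl)oxolan-3-yl]methanone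
Conditions: undivided cell, graphite felt (+)/Pt (–), constant current 3 mA, 0.02 M substrate, nBu4NBF4 (0.1 M), 2,6-lutidine (1 equiv), HFIP/MeCN 1:4, rt, 2.2 F/mol
Reagents that add atoms: none
Why: Proposed new method: the anode oxidises the electron-rich free 4-alkylguaiacol ring (2 e⁻/2 H⁺, H2 evolved at the cathode) to a p-quinone methide at C7'. The primary OH on C8' of the neighbouring carbon (the CH2OH that sits γ to C7') adds 5-exo in an oxa-Michael step to close the THF ring. Addition is reversible in HFIP, so the Ar group ends up trans to both the cis-disposed CH2OH and aroyl groups, which sets C7' as S. The closest known reactions are DDQ or anodic p-quinone methide formation from 4-alkylphenols with intermolecular alcohol trapping, and electrochemical benzylic C–H etherification. What is new is the intramolecular, dehydrogenative ring closure on an unprotected polyhydroxylated lignan, with the second ring electronically blocked by the ketone.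

**Step 4**
Reactants: 4
Product: 5, [(2S,3R,4R)-4-[(R)-hydroxy(4-hydroxy-3-methoxyphenyl)methyl]-2-(4-hydroxy-3-methoxyphenyl)oxolan-3-yl]methanol
Conditions: Me4NBH(OAc)3 (6 equiv), MeCN/AcOH 1:1, –10 °C → rt, 24 h
Reagents that add atoms: none
Why: This is a hydroxyl-directed reduction of the Evans–Saksena type. The primary OH on C8 (the CH2OH on C3 of the ring), cis to the ketone, exchanges onto boron and delivers hydride intramolecularly to the carbonyl face on its own side. That face is the one syn to C8, which gives the 7R carbinol. The ring ether, phenols and aryl ethers are inert to the reagent.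

## Compound list
1 | (3R,4R)-7-hydroxymatairesinol (C7 unspecified) | COc1cc(C[C@H]2C(=O)OC[C@@H]2C(O)c2ccc(O)c(OC)c2)ccc1O | starting material
2 | (2R,3R)-7-hydroxysecoisolariciresinol (C1 unspecified) | COc1cc(C[C@@H](CO)[C@H](CO)C(O)c2ccc(O)c(OC)c2)ccc1O | intermediate
3 | (2R,3R)-7-oxo-secoisolariciresinol | COc1cc(C[C@@H](CO)[C@H](CO)C(=O)c2ccc(O)c(OC)c2)ccc1O | intermediate
4 | (4-hydroxy-3-methoxyphenyl)[(3R,4R,5S)-4-(hydroxymethyl)-5-(4-hydroxy-3-methoxyphenyl)oxolan-3-yl]methanone | COc1cc([C@H]2OC[C@H](C(=O)c3ccc(O)c(OC)c3)[C@@H]2CO)ccc1O | intermediate
5 | [(2S,3R,4R)-4-[(R)-hydroxy(4-hydroxy-3-methoxyphenyl)methyl]-2-(4-hydroxy-3-methoxyphenyl)oxolan-3-yl]methanol | COc1cc([C@H]2OC[C@H]([C@@H](O)c3ccc(O)c(OC)c3)[C@@H]2CO)ccc1O | target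

Formula check: 1 is C20H22O7, 2 is C20H26O7 (+4H), 3 is C20H24O7 (–2H), 4 is C20H22O7 (–2H), 5 is C20H24O7 (+2H), which matches the target.

## Totals
Total steps: 4. Longest linear sequence: 4.

## Three steps most likely to fail
1. **Step 3 (proposed new method; anodic cyclisation).** Over-oxidation of the product phenol, or retro-aldol/dehydration of the β-hydroxy ketone, could lower the yield. Fallback (known chemistry): peracetylate 3 (Ac2O, pyridine), brominate only the C7' benzylic CH2 (NBS, hν), then treat with K2CO3/MeOH. This removes all acetates and generates the same p-quinone methide by 1,6-elimination of bromide, and the pendant OH then closes the ring.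
2. **Step 4 (diastereoselectivity at C7).** The γ-hydroxy-directed delivery goes through a 7-membered transition state, and undirected Felkin/chelation control would favour 7S. Fallback: reduce 4 with NaBH4 to give mainly the 7S epimer. Acetylate the phenols and primary OH (Ac2O, pyridine, no DMAP). Invert C7 by Mitsunobu (p-nitrobenzoic acid, PPh3, DIAD), then remove all esters with K2CO3/MeOH to give 5.
3. **Step 2 (chemoselective oxidation).** MnO2 may oxidise the phenols or trigger retro-aldol of the product. Fallback: reverse the order. Oxidise 1 at the lactone stage (Pd/C, O2) to 7-oxomatairesinol, then open the lactone with LiBH4 in THF at 0 °C, where the phenolate-deactivated aryl ketone survives, to give 3.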